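## The problem

The target is a 2-oxaspiro[4.5]decane. A fully substituted tetrahydrofuran (ring A: C1, O2, C3, C4, C5) shares the quaternary carbon C5 with a 7-methoxycyclohexa-6,9-dien-8-one (ring B). C1 carries an exocyclic carbon C1' bearing an aryl ether and a hydroxymethyl group, C3 a guaiacyl group, and C4 a hydroxymethyl group.

There are five stereocentres. C1' and C1 are neighbouring oxygenated carbons in a syn relationship, the pattern an auxiliary-controlled glycolate aldol delivers. C1 can then steer C4 across a five-membered ring, and C4 steers its neighbour C3.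

C5 is stereogenic only because one of its two enone arms carries the methoxy group. It can therefore be set late by telling the two arms apart. The C4 hydroxymethyl group lies on the same face of ring A as the arm to be methoxylated and is the handle for that.

The molecule is fragile. The cross-conjugated dienone rearranges in strong acid and would be cleaved by retro-aldol aromatisation if an alkoxide ever sat on C1. The C3-O2 bond is a para-hydroxybenzyl ether that ionises with acid or oxidants, and the free guaiacol is easily oxidised.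

The same feature offers the key step. C3 is a para-hydroxybenzylic carbon bonded to O2, so O2-C3 can be made by two-electron oxidation of a 4-hydroxy-3-methoxybenzyl group on C4 to a quinone methide that the C1 hydroxyl captures.

## Retrosynthesis

**Methoxy group and C5 (39 back to 31).** Target 39 is the desilylation product of 38. The C7-OMe bond of 38 is cut back to diosphenol 37, and 37 to the C7-hydroxy ketone 36, which comes from tricyclic keto ether 34 (phenol 33) by enolate oxidation. In 33 the C4 hydroxymethyl oxygen has added to C6 of symmetric dienone 31. It can reach only the arm on its own face, so this conjugate addition distinguishes the arms and fixes C5. It also leaves C7 as the only enolisable carbon, so oxygen goes to the right place. An undirected epoxidation of 31 would prefer the less hindered, wrong arm. The forward steps must tolerate a beta-alkoxy ketone enolate and must reopen the ether ring once C7 is oxygenated.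

**Ring B unsaturation (31 back to 26).** Both C=C bonds of 31 are removed to give ketone 28, its ketal 27 and the free phenol alcohol 26. A saturated, ketal-protected ring B has no stereocentre at C5 and survives the carbanion and hydride steps needed earlier. The dienone must appear only after O2-C3 exists, since a free C1 hydroxyl next to a 4,4-disubstituted dienone would fragment with aromatisation. The dehydrogenation needs the phenol and the primary alcohol masked, hence diacetate 27.

**Ring A, the key cut (26 back to 24).** The O2-C3 bond is cut to benzyl diol 24. This removes a ring and a stereocentre, and turns C3 into a plain benzylic methylene that can be introduced by alkylation. Cutting C1-O2 instead would need substitution at a neopentyl carbon. The forward reaction must oxidise only the free phenol, lose the C3 proton to give quinone methide 25, and close with the aryl group trans to the C4 substituent.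

**Benzyl group and diol (24 back to 16 and 20).** Diol 24 is the hydride reduction and phenol desilylation product of lactone 22. The C4-C3 bond of 22 is cut to lactone 16 and benzylic bromide 20. Tying C1-O and the C4 carboxyl carbon into a gamma-lactone makes C4 an enolate carbon and lets the C1 substituent direct the benzyl group to the opposite face. An acyclic ester would offer no such control. The alkylation has to proceed next to a quaternary carbon.

**C1-C1' bond (16 back to 10 and 6).** Lactone 16 is the silyl ether of 15, formed by lactonisation of diol ester 14, the reduction product of aldol adduct 13. Cutting C1-C1' of 13 gives glycolate imide 10 and aldehyde 6. This sets both oxygenated centres in one reagent-controlled step and brings in the aryl ether ready-made. Later etherification at hindered C1' would be much harder. The aldol must accept an aldehyde on a quaternary carbon.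

**Quaternary carbon (6 back to 1 and 2).** Aldehyde 6 comes from nitrile 4, made by alkylation of nitrile 1 with bromoacetate 2. A nitrile is chosen over an ester at this carbon because its partial reduction stops at the imine stage and leaves the tert-butyl ester arm untouched.

**Side fragments.** Imide 10 is the silyl ether of 9, assembled from phenol 7 and chloroacetyl imide 8 by etherification. Bromide 20 comes from vanillin 17 through 18 and 19.

## Roads not taken

**Alternative 1:** Ring B is cut at C5-C10 and C6-C7. Forward, trans-1-methoxy-3-(trimethylsilyloxy)buta-1,3-diene A2 adds to the exocyclic alkene of the trans-disubstituted alpha-methylene lactone A1. Acid work-up gives spiro lactone cyclohexenone A3.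
- Merits: ring B and the C5 stereocentre form in one step, the diene arriving anti to the C4 substituent. A3 already has the two arms differentiated (enone on the anti arm, saturated syn arm with C7 as the only enolisable carbon). It needs no relay and no double dehydrogenation.
- Weak points: a 1,1-disubstituted acrylate-type dienophile needs forcing conditions with an acid-sensitive diene. More seriously, C1 of A3 is a lactone carbonyl. C1-C1' and both C1 and C1' would have to be made by adding an alpha-aryloxy carbon nucleophile to a neopentyl lactone beside an enone and then reducing the lactol, with no reliable control of the exocyclic centre.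
- Comparison: this road is better at C5 and shorter around ring B. The chosen plan answers with a three-operation relay (steps 18, 20, 21) but fixes C1 and C1' by auxiliary control in step 5.

**Alternative 2:** The cuts are C1-C1' and C1'-O(aryl). Forward, a dirhodium tetracarboxylate catalyst converts ethyl diazoacetate A5 and phenol A6 into an oxonium ylide. This is trapped by the oxocarbenium ion from spiro lactol acetate A4 to give alpha-aryloxy ester A7.
- Merits: the most convergent of all. Two bonds and the aryl ether form on a complete methoxydienone core, and only an ester reduction and desilylation would remain.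
- Weak points: protic oxonium ylides collapse by 1,2-hydrogen shift unless a very reactive electrophile intercepts them, and the cation at C1 is neopentyl. Its two faces differ only through remote groups and C1' forms without control, so up to four diastereomers are possible. The dienone is itself a Michael acceptor and a cyclopropanation partner. Ionising the acetate with a Lewis acid invites dienone-phenol rearrangement. A4 still requires the methoxy and C5 problem to be solved beforehand.
- Comparison: if selective, it would be shorter and more convergent than the chosen plan, which is linear after step 12. The chosen plan sets the C1/C1' pair under reagent control.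

**Alternative 3:** The cuts are O2-C3 and C5-C1. Forward, a metal triflate Lewis acid opens the 1-aryl spiro[2.5]octa-4,7-dien-6-one A8 to a phenolate and a benzylic cation. The aldehyde oxygen of ketoaldehyde A9 bonds to C3 and the phenolate para carbon bonds to the aldehyde carbon, giving 1-acyl spiro dienone tetrahydrofuran A10.
- Merits: ring A and the dienone are assembled in one step from two small pieces, with no ketone dehydrogenation.
- Weak points: formal [3+2] additions of donor-acceptor cyclopropanes to aldehydes are established for gem-diester acceptors. Here the opened form is an aromatic phenolate that must be dearomatised again by para C-C bond formation, against O-attack. A10 has a symmetric dienone, so the methoxy group and C5 remain to be solved as in the chosen plan. C1' is a ketone that must become the aryl ether stereocentre by reduction and inverting etherification at a hindered carbon.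
- Comparison: shorter to the core than the chosen plan. The chosen plan is longer but gives every stereocentre a defined controller and installs the aryl ether before the molecule is crowded.

Key step: step 14

## Route

Abbreviations: TBS = tert-butyldimethylsilyl; TIPS = triisopropylsilyl; ArO = 2-methoxy-4-[3-(TBS-oxy)propyl]phenoxy (the ring D aryl ether). Locants C1 to C10 and C1' are those of the target.

Assumption: the configuration at C7 of 36 is left open, because step 21 destroys that centre and either epimer serves.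

Assumption: the 2-methoxy enone arm of 38 and 39 is taken not to re-add the C4 hydroxymethyl group, in line with the target itself being the open hydroxymethyl dienone.

Step 1
Reactants: 1 1,4-dioxaspiro[4.5]decane-8-carbonitrile; 2 tert-butyl bromoacetate
Product: 4 tert-butyl 2-(8-cyano-1,4-dioxaspiro[4.5]decan-8-yl)acetate, via lithiated nitrile 3 (not isolated)
Conditions: LiN(iPr)2, THF, -78 °C; then 2, -78 °C to rt
Reagents that add atoms: none
Why: Alkylation of a nitrile-stabilised tertiary carbanion with an alpha-bromo ester (SN2) should build the quaternary carbon that becomes C5; no stereocentre is formed.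

Step 2
Reactants: 4 tert-butyl 2-(8-cyano-1,4-dioxaspiro[4.5]decan-8-yl)acetate
Product: 6 tert-butyl 2-(8-formyl-1,4-dioxaspiro[4.5]decan-8-yl)acetate, via N-aluminated aldimine 5 (not isolated)
Conditions: iBu2AlH (1.2 equiv), toluene, -78 °C; then aq. KNaC4H4O6, pH 5 acetate buffer, rt
Reagents that add atoms: water, O
Why: Partial hydride reduction of a nitrile stops at the N-aluminated imine, which is hydrolysed on work-up; the tert-butyl ester is the least reactive ester class towards iBu2AlH at -78 °C and the ketal is inert.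

Step 3
Reactants: 7 4-(3-hydroxypropyl)-2-methoxyphenol; 8 (4R)-4-benzyl-3-(chloroacetyl)-1,3-oxazolidin-2-one
Product: 9 (4R)-4-benzyl-3-{[4-(3-hydroxypropyl)-2-methoxyphenoxy]acetyl}-1,3-oxazolidin-2-one
Conditions: K2CO3, NaI (cat.), acetone, 50 °C
Reagents that add atoms: none
Why: Williamson etherification with Finkelstein catalysis; carbonate deprotonates only the phenol, and the alpha-chloro carbonyl carbon is a far better electrophile for phenoxide than the imide carbonyl.

Step 4
Reactants: 9 (4R)-4-benzyl-3-{[4-(3-hydroxypropyl)-2-methoxyphenoxy]acetyl}-1,3-oxazolidin-2-one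
Product: 10 (4R)-4-benzyl-3-(ArO-acetyl)-1,3-oxazolidin-2-one
Conditions: TBSCl, imidazole, DMF, rt
Reagents that add atoms: tert-butyldimethylsilyl chloride, CC(C)(C)[Si](C)(C)Cl
Why: Standard silylation of a primary alcohol; the imide is stable to imidazole.

Step 5
Reactants: 10 (4R)-4-benzyl-3-(ArO-acetyl)-1,3-oxazolidin-2-one; 6 tert-butyl 2-(8-formyl-1,4-dioxaspiro[4.5]decan-8-yl)acetate
Product: 13 (4R)-4-benzyl-3-[(2R,3S)-2-ArO-3-hydroxy-3-{8-[2-(tert-butoxy)-2-oxoethyl]-1,4-dioxaspiro[4.5]decan-8-yl}propanoyl]-1,3-oxazolidin-2-one, via boron enolate 11 (not isolated), via boron aldolate 12 (not isolated)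
Conditions: Bu2BOTf, iPr2NEt, CH2Cl2, -78 to 0 °C; then 6, -78 to 0 °C; then pH 7 buffer, MeOH, H2O2, 0 °C
Reagents that add atoms: none
Why: Evans syn-aldol through the Z(O) dibutylboron glycolate enolate and a chair Zimmerman-Traxler transition state with opposed dipoles; the (R)-benzyl group shields one enolate face, which should set C1 as S and C1' syn to it. The aldehyde has no alpha hydrogen and cannot enolise.

Step 6
Reactants: 13 the syn-aldol adduct
Product: 14 tert-butyl 2-{8-[(1S,2S)-2-ArO-1,3-dihydroxypropyl]-1,4-dioxaspiro[4.5]decan-8-yl}acetate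
Conditions: NaBH4, THF/H2O (4:1), 0 °C to rt
Reagents that add atoms: none
Why: Reductive cleavage of an N-acyl oxazolidinone with borohydride in wet THF; the alpha-aryloxy imide is far more electrophilic than the tert-butyl ester, and the auxiliary is released for recovery.

Step 7
Reactants: 14 the diol tert-butyl ester
Product: 15 (1S)-8,8-ethylenedioxy-1-[(1S)-1-ArO-2-hydroxyethyl]-2-oxaspiro[4.5]decan-3-one
Conditions: camphorsulfonic acid (cat.), toluene, 4 Å molecular sieves, 60 °C
Reagents that add atoms: none
Why: Acid-catalysed lactonisation (intramolecular transesterification, 5-exo-trig) helped by the Thorpe-Ingold effect of the quaternary carbon; only the secondary C1 hydroxyl can close a five-membered ring, and the dry medium spares ketal and silyl ether.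

Step 8
Reactants: 15 the hydroxy lactone
Product: 16 (1S)-8,8-ethylenedioxy-1-[(1S)-1-ArO-2-(TBS-oxy)ethyl]-2-oxaspiro[4.5]decan-3-one
Conditions: TBSCl, imidazole, DMF, rt
Reagents that add atoms: tert-butyldimethylsilyl chloride, CC(C)(C)[Si](C)(C)Cl
Why: Standard silylation of the only free (primary) hydroxyl.

Step 9
Reactants: 17 vanillin
Product: 18 4-(TBS-oxy)-3-methoxybenzaldehyde
Conditions: TBSCl, imidazole, DMF, rt
Reagents that add atoms: tert-butyldimethylsilyl chloride, CC(C)(C)[Si](C)(C)Cl
Why: Standard phenol silylation.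

Step 10
Reactants: 18 4-(TBS-oxy)-3-methoxybenzaldehyde
Product: 19 [4-(TBS-oxy)-3-methoxyphenyl]methanol
Conditions: NaBH4, MeOH, 0 °C
Reagents that add atoms: none
Why: Borohydride reduction of an aryl aldehyde; the aryl silyl ether survives the short cold exposure.

Step 11
Reactants: 19 [4-(TBS-oxy)-3-methoxyphenyl]methanol
Product: 20 4-(bromomethyl)-2-methoxyphenyl TBS ether
Conditions: CBr4, PPh3, CH2Cl2, 0 °C; used at once
Reagents that add atoms: carbon tetrabromide, BrC(Br)(Br)Br
Why: Appel bromination under neutral conditions, suited to an acid-sensitive, electron-rich benzylic alcohol.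

Step 12
Reactants: 16 the silyl lactone; 20 the benzylic bromide
Product: 22 (1S,4R)-4-[4-(TBS-oxy)-3-methoxybenzyl]-8,8-ethylenedioxy-1-[(1S)-1-ArO-2-(TBS-oxy)ethyl]-2-oxaspiro[4.5]decan-3-one, via lithium enolate 21 (not isolated)
Conditions: LiN(iPr)2, THF, -78 °C; then 20, DMPU, -78 to -30 °C
Reagents that add atoms: none
Why: Alkylation of a gamma-substituted gamma-butyrolactone enolate; the two faces of the enolate differ only by the bulky C1 substituent, so the bromide should enter anti to it (1,3-induction), the trans-selective benzylation pattern established for lignan lactones, and set C4 as R.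

Step 13
Reactants: 22 the benzyl lactone
Product: 24 (2R)-2-{8-[(1S,2S)-2-ArO-1-hydroxy-3-(TBS-oxy)propyl]-1,4-dioxaspiro[4.5]decan-8-yl}-3-(4-hydroxy-3-methoxyphenyl)propan-1-ol, via silyl ether diol 23 (not isolated)
Conditions: LiAlH4, THF, 0 °C; then H2O, aq. NaOH, MeOH, rt
Reagents that add atoms: none
Why: Hydride reduction of the lactone to the 1,4-diol; the basic methanolic work-up then cleaves the aryl silyl ether, which is far more base-labile than the two alkyl TBS ethers.

Step 14
Reactants: 24 the benzyl diol with free phenol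
Product: 26 [(1S,3S,4R)-8,8-ethylenedioxy-3-(4-hydroxy-3-methoxyphenyl)-1-[(1S)-1-ArO-2-(TBS-oxy)ethyl]-2-oxaspiro[4.5]decan-4-yl]methanol, via quinone methide 25 (not isolated)
Conditions: graphite anode, Pt cathode, undivided cell, constant current (2.2 F/mol), nBu4NBF4 (0.1 M), 2,6-lutidine, CH2Cl2/(CF3)2CHOH (4:1), rt
Reagents that add atoms: none
Why: At the anode the free guaiacol, the most electron-rich site of 24, loses two electrons and two protons (phenoxyl radical, phenoxonium ion, loss of the C3 proton) to give para-quinone methide 25, while the base carries the protons to the cathode, where they leave as hydrogen. The secondary C1 hydroxyl adds to the methide carbon in an oxa-1,6-addition that restores the arene and forms O2-C3. The closest known reaction type is the oxidative cyclisation of 4-hydroxybenzyl diols through quinone methides to 2-aryltetrahydrofuran lignans with chemical two-electron oxidants, joined with the anodic benzylic alkoxylation of 4-alkyl-2-methoxyphenols. Ring A closes 5-exo-trig; the primary hydroxyl could only close a four-membered ring and stays free. The new centre C3 is controlled by C4: the aryl group takes the side trans to the C4 hydroxymethyl group, and because the para-hydroxybenzyl ether can reopen to 25 in the lutidinium-buffered anolyte the ring should settle in that arrangement. The step needs the phenol to be oxidised in preference to the dialkoxyarene, which the gap of several hundred millivolts between their potentials secures. It also needs the phenoxonium stage to lose the C3 proton before oxygen attacks the ring carbons, which the hindered base and the non-nucleophilic fluorinated medium favour. Passing only the theoretical charge at low current density limits further oxidation of 26.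

Step 15
Reactants: 26 the spiro tetrahydrofuran with free phenol and hydroxymethyl group
Product: 27 diacetate of 26 (aryl acetate and C4 acetoxymethyl)
Conditions: Ac2O, pyridine, DMAP (cat.), CH2Cl2, rt
Reagents that add atoms: acetic anhydride, CC(=O)OC(C)=O
Why: Standard acetylation; it masks the two groups that the oxidant of step 17 would attack and makes the C3 benzylic ether less prone to ionise in step 16.

Step 16
Reactants: 27 the diacetate ketal
Product: 28 ketone: (1S,3S,4R)-4-(acetoxymethyl)-3-(4-acetoxy-3-methoxyphenyl)-1-[(1S)-1-ArO-2-(TBS-oxy)ethyl]-2-oxaspiro[4.5]decan-8-one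
Conditions: pyridinium p-toluenesulfonate, acetone/H2O (10:1), 50 °C
Reagents that add atoms: water, O
Why: Mild acid-catalysed ketal hydrolysis by exchange with acetone; primary TBS ethers and acetates tolerate these conditions.

Step 17
Reactants: 28 the ketone
Product: 31 dienone: (1S,3S,4R)-4-(acetoxymethyl)-3-(4-acetoxy-3-methoxyphenyl)-1-[(1S)-1-ArO-2-(TBS-oxy)ethyl]-2-oxaspiro[4.5]deca-6,9-dien-8-one, via syn-arm enone 29 (not isolated), via anti-arm enone 30 (not isolated)
Conditions: IBX (4 equiv), 4-methoxypyridine N-oxide (4 equiv), DMSO, rt to 40 °C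
Reagents that add atoms: none
Why: Two successive IBX dehydrogenations of the ketone through its enol; the N-oxide complex works near room temperature, below the range where electron-rich benzylic positions are attacked, and C5 has no hydrogen, so the product stays a cross-conjugated dienone.

Step 18
Reactants: 31 the dienone diacetate
Product: 33 tricyclic keto ether with free phenol (C4 hydroxymethyl oxygen bonded to C6, C9=C10 enone kept), via deacetylated dienone 32 (not isolated)
Conditions: K2CO3, MeOH, 0 °C to rt
Reagents that add atoms: none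
Why: Zemplén-type methanolysis of both acetates, then intramolecular oxa-Michael addition (5-exo-trig) of the primary alkoxide; the tether reaches only the enone arm on its own face of ring A, giving the cis-fused ether. This desymmetrises the dienone and fixes C5 as in the target, with C6 as a temporary centre.

Step 19
Reactants: 33 the tricyclic keto ether phenol
Product: 34 TIPS ether of 33
Conditions: TIPSCl, imidazole, DMF, rt
Reagents that add atoms: triisopropylsilyl chloride, CC(C)[Si](Cl)(C(C)C)C(C)C
Why: Silylation of the only free hydroxyl; the TIPS aryl ether is chosen to survive the carbonate of step 21 and to keep the para-hydroxybenzyl ether from opening under base.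

Step 20
Reactants: 34 the TIPS-protected tricyclic keto ether
Product: 36 C7-hydroxy ketone (alpha'-hydroxy enone, C7 configuration open), via sodium dienolate 35 (not isolated)
Conditions: NaN(SiMe3)2, THF, -78 °C; then 2-(phenylsulfonyl)-3-phenyloxaziridine, -78 °C; AcOH quench
Reagents that add atoms: 2-(phenylsulfonyl)-3-phenyloxaziridine, O=S(=O)(N1OC1c1ccccc1)c1ccccc1
Why: Davis oxidation of a cross-conjugated enone enolate; C7 is the only carbon with enolisable hydrogens (C9 is vinylic, C5 quaternary), so oxygen enters at C7 alone, and the low temperature holds back beta-elimination of the ether oxygen.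

Step 21
Reactants: 36 the C7-hydroxy ketone
Product: 38 tris-silyl ether of the target (7-methoxy dienone with free C4 hydroxymethyl group; phenol as TIPS ether, both side-chain primary alcohols as TBS ethers), via diosphenol 37 (not isolated)
Conditions: K2CO3, Me2SO4, acetone (degassed), 50 °C
Reagents that add atoms: dimethyl sulfate, COS(=O)(=O)OC
Why: E1cB retro-oxa-Michael opening of the alpha-hydroxy beta-alkoxy ketone gives the diosphenol, whose potassium salt is O-methylated by the hard electrophile (classical diosphenol methyl ether formation). The primary alcohol released is not alkylated by carbonate, and the methoxy group sits on the arm that the relay had marked.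

Step 22
Reactants: 38 the tris-silyl ether
Product: 39 (1S,3S,4R,5S)-3-(4-hydroxy-3-methoxyphenyl)-1-{(1S)-2-hydroxy-1-[4-(3-hydroxypropyl)-2-methoxyphenoxy]ethyl}-4-(hydroxymethyl)-7-methoxy-2-oxaspiro[4.5]deca-6,9-dien-8-one
Conditions: Bu4NF, AcOH (1:1), THF, 0 °C to rt
Reagents that add atoms: none
Why: Fluoride-mediated cleavage of the aryl TIPS and the two primary TBS ethers; buffering with acetic acid keeps the medium near neutral, so that neither phenoxide-driven opening of ring A nor base-induced changes at the dienone should occur.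

## Compound list

ArO = 2-methoxy-4-[3-(tert-butyldimethylsilyloxy)propyl]phenoxy; TBS = tert-butyldimethylsilyl; TIPS = triisopropylsilyl.

1 | 1,4-dioxaspiro[4.5]decane-8-carbonitrile | N#CC1CCC2(CC1)OCCO2 | starting material
2 | tert-butyl bromoacetate | CC(C)(C)OC(=O)CBr | starting material
3 | lithiated nitrile of 1 (not isolated) | [Li+].N#C[C-]1CCC2(CC1)OCCO2 | intermediate
4 | tert-butyl 2-(8-cyano-1,4-dioxaspiro[4.5]decan-8-yl)acetate | N#CC1(CC(=O)OC(C)(C)C)CCC2(CC1)OCCO2 | intermediate
5 | N-(diisobutylaluminio) aldimine of 6 (not isolated) | CC(C)C[Al](CC(C)C)N=CC1(CC(=O)OC(C)(C)C)CCC2(CC1)OCCO2 | intermediate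
6 | tert-butyl 2-(8-formyl-1,4-dioxaspiro[4.5]decan-8-yl)acetate | O=CC1(CC(=O)OC(C)(C)C)CCC2(CC1)OCCO2 | intermediate
7 | 4-(3-hydroxypropyl)-2-methoxyphenol (dihydroconiferyl alcohol) | COc1cc(CCCO)ccc1O | starting material
8 | (4R)-4-benzyl-3-(chloroacetyl)-1,3-oxazolidin-2-one | ClCC(=O)N1[C@H](Cc2ccccc2)COC1=O | starting material
9 | (4R)-4-benzyl-3-{[4-(3-hydroxypropyl)-2-methoxyphenoxy]acetyl}-1,3-oxazolidin-2-one | COc1cc(CCCO)ccc1OCC(=O)N1[C@H](Cc2ccccc2)COC1=O | intermediate
10 | (4R)-4-benzyl-3-(ArO-acetyl)-1,3-oxazolidin-2-one | COc1cc(CCCO[Si](C)(C)C(C)(C)C)ccc1OCC(=O)N1[C@H](Cc2ccccc2)COC1=O | intermediate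
11 | Z(O)-dibutylboron enolate of 10 (not isolated) | CCCCB(CCCC)O/C(=C\Oc1ccc(CCCO[Si](C)(C)C(C)(C)C)cc1OC)N1[C@H](Cc2ccccc2)COC1=O | intermediate
12 | O-dibutylboryl derivative (boron aldolate) of 13 (not isolated) | O=C(N1[C@H](Cc2ccccc2)COC1=O)[C@H](Oc1ccc(CCCO[Si](C)(C)C(C)(C)C)cc1OC)[C@@H](OB(CCCC)CCCC)C1(CC(=O)OC(C)(C)C)CCC2(CC1)OCCO2 | intermediate
13 | (4R)-4-benzyl-3-[(2R,3S)-2-ArO-3-hydroxy-3-{8-[2-(tert-butoxy)-2-oxoethyl]-1,4-dioxaspiro[4.5]decan-8-yl}propanoyl]-1,3-oxazolidin-2-one | O=C(N1[C@H](Cc2ccccc2)COC1=O)[C@H](Oc1ccc(CCCO[Si](C)(C)C(C)(C)C)cc1OC)[C@@H](O)C1(CC(=O)OC(C)(C)C)CCC2(CC1)OCCO2 | intermediate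
14 | tert-butyl 2-{8-[(1S,2S)-2-ArO-1,3-dihydroxypropyl]-1,4-dioxaspiro[4.5]decan-8-yl}acetate | OC[C@H](Oc1ccc(CCCO[Si](C)(C)C(C)(C)C)cc1OC)[C@@H](O)C1(CC(=O)OC(C)(C)C)CCC2(CC1)OCCO2 | intermediate
15 | (1S)-8,8-ethylenedioxy-1-[(1S)-1-ArO-2-hydroxyethyl]-2-oxaspiro[4.5]decan-3-one | O=C1CC2(CCC3(CC2)OCCO3)[C@H](O1)[C@H](CO)Oc1ccc(CCCO[Si](C)(C)C(C)(C)C)cc1OC | intermediate
16 | (1S)-8,8-ethylenedioxy-1-[(1S)-1-ArO-2-(TBS-oxy)ethyl]-2-oxaspiro[4.5]decan-3-one | O=C1CC2(CCC3(CC2)OCCO3)[C@H](O1)[C@H](CO[Si](C)(C)C(C)(C)C)Oc1ccc(CCCO[Si](C)(C)C(C)(C)C)cc1OC | intermediate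
17 | vanillin (4-hydroxy-3-methoxybenzaldehyde) | COc1cc(C=O)ccc1O | starting material
18 | 4-(TBS-oxy)-3-methoxybenzaldehyde | COc1cc(C=O)ccc1O[Si](C)(C)C(C)(C)C | intermediate
19 | [4-(TBS-oxy)-3-methoxyphenyl]methanol | COc1cc(CO)ccc1O[Si](C)(C)C(C)(C)C | intermediate
20 | 4-(bromomethyl)-2-methoxyphenyl TBS ether | COc1cc(CBr)ccc1O[Si](C)(C)C(C)(C)C | intermediate
21 | lithium enolate of lactone 16 (not isolated) | [Li]OC1=CC2(CCC3(CC2)OCCO3)[C@H](O1)[C@H](CO[Si](C)(C)C(C)(C)C)Oc1ccc(CCCO[Si](C)(C)C(C)(C)C)cc1OC | intermediate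
22 | (1S,4R)-4-[4-(TBS-oxy)-3-methoxybenzyl]-8,8-ethylenedioxy-1-[(1S)-1-ArO-2-(TBS-oxy)ethyl]-2-oxaspiro[4.5]decan-3-one (benzyl trans to the C1 side chain) | O=C1[C@H](Cc2ccc(O[Si](C)(C)C(C)(C)C)c(OC)c2)C2(CCC3(CC2)OCCO3)[C@H](O1)[C@H](CO[Si](C)(C)C(C)(C)C)Oc1ccc(CCCO[Si](C)(C)C(C)(C)C)cc1OC | intermediate
23 | (2R)-2-{8-[(1S,2S)-2-ArO-1-hydroxy-3-(TBS-oxy)propyl]-1,4-dioxaspiro[4.5]decan-8-yl}-3-[4-(TBS-oxy)-3-methoxyphenyl]propan-1-ol (not isolated) | OC[C@H](Cc1ccc(O[Si](C)(C)C(C)(C)C)c(OC)c1)C1(CCC2(CC1)OCCO2)[C@H](O)[C@H](CO[Si](C)(C)C(C)(C)C)Oc1ccc(CCCO[Si](C)(C)C(C)(C)C)cc1OC | intermediate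
24 | (2R)-2-{8-[(1S,2S)-2-ArO-1-hydroxy-3-(TBS-oxy)propyl]-1,4-dioxaspiro[4.5]decan-8-yl}-3-(4-hydroxy-3-methoxyphenyl)propan-1-ol (key-step precursor) | OC[C@H](Cc1ccc(O)c(OC)c1)C1(CCC2(CC1)OCCO2)[C@H](O)[C@H](CO[Si](C)(C)C(C)(C)C)Oc1ccc(CCCO[Si](C)(C)C(C)(C)C)cc1OC | intermediate
25 | para-quinone methide of 24, methide carbon C3, exocyclic double bond geometry open (not isolated) | OC[C@H](C=C1C=CC(=O)C(OC)=C1)C1(CCC2(CC1)OCCO2)[C@H](O)[C@H](CO[Si](C)(C)C(C)(C)C)Oc1ccc(CCCO[Si](C)(C)C(C)(C)C)cc1OC | intermediate
26 | [(1S,3S,4R)-8,8-ethylenedioxy-3-(4-hydroxy-3-methoxyphenyl)-1-[(1S)-1-ArO-2-(TBS-oxy)ethyl]-2-oxaspiro[4.5]decan-4-yl]methanol (key-step product; aryl trans to hydroxymethyl, hydroxymethyl cis to the C1 side chain) | O1CCOC12CCC3(CC2)[C@H](CO)[C@@H](c2ccc(O)c(OC)c2)O[C@@H]3[C@H](CO[Si](C)(C)C(C)(C)C)Oc1ccc(CCCO[Si](C)(C)C(C)(C)C)cc1OC | intermediate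
27 | diacetate of 26: [(1S,3S,4R)-3-(4-acetoxy-3-methoxyphenyl)-8,8-ethylenedioxy-1-[(1S)-1-ArO-2-(TBS-oxy)ethyl]-2-oxaspiro[4.5]decan-4-yl]methyl acetate | O1CCOC12CCC3(CC2)[C@H](COC(C)=O)[C@@H](c2ccc(OC(C)=O)c(OC)c2)O[C@@H]3[C@H](CO[Si](C)(C)C(C)(C)C)Oc1ccc(CCCO[Si](C)(C)C(C)(C)C)cc1OC | intermediate
28 | (1S,3S,4R)-4-(acetoxymethyl)-3-(4-acetoxy-3-methoxyphenyl)-1-[(1S)-1-ArO-2-(TBS-oxy)ethyl]-2-oxaspiro[4.5]decan-8-one | O=C1CCC2(CC1)[C@H](COC(C)=O)[C@@H](c1ccc(OC(C)=O)c(OC)c1)O[C@@H]2[C@H](CO[Si](C)(C)C(C)(C)C)Oc1ccc(CCCO[Si](C)(C)C(C)(C)C)cc1OC | intermediate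
29 | mono-enone of 28 with the C6=C7 double bond on the arm syn to the C4 acetoxymethyl group (not isolated) | O=C1C=C[C@]2(CC1)[C@H](COC(C)=O)[C@@H](c1ccc(OC(C)=O)c(OC)c1)O[C@@H]2[C@H](CO[Si](C)(C)C(C)(C)C)Oc1ccc(CCCO[Si](C)(C)C(C)(C)C)cc1OC | intermediate
30 | mono-enone of 28 with the C9=C10 double bond on the arm anti to the C4 acetoxymethyl group (not isolated) | O=C1C=C[C@@]2(CC1)[C@H](COC(C)=O)[C@@H](c1ccc(OC(C)=O)c(OC)c1)O[C@@H]2[C@H](CO[Si](C)(C)C(C)(C)C)Oc1ccc(CCCO[Si](C)(C)C(C)(C)C)cc1OC | intermediate
31 | (1S,3S,4R)-4-(acetoxymethyl)-3-(4-acetoxy-3-methoxyphenyl)-1-[(1S)-1-ArO-2-(TBS-oxy)ethyl]-2-oxaspiro[4.5]deca-6,9-dien-8-one | O=C1C=CC2(C=C1)[C@H](COC(C)=O)[C@@H](c1ccc(OC(C)=O)c(OC)c1)O[C@@H]2[C@H](CO[Si](C)(C)C(C)(C)C)Oc1ccc(CCCO[Si](C)(C)C(C)(C)C)cc1OC | intermediate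
32 | deacetylated dienone: (1S,3S,4R)-3-(4-hydroxy-3-methoxyphenyl)-4-(hydroxymethyl)-1-[(1S)-1-ArO-2-(TBS-oxy)ethyl]-2-oxaspiro[4.5]deca-6,9-dien-8-one (not isolated) | O=C1C=CC2(C=C1)[C@H](CO)[C@@H](c1ccc(O)c(OC)c1)O[C@@H]2[C@H](CO[Si](C)(C)C(C)(C)C)Oc1ccc(CCCO[Si](C)(C)C(C)(C)C)cc1OC | intermediate
33 | tricyclic keto ether: oxa-Michael adduct of 32 with the C4 hydroxymethyl oxygen bonded to C6 (new tetrahydrofuran cis-fused to rings A and B, C6-H cis to the C5-C1 bond), C9=C10 enone kept, free phenol | O=C1C=C[C@@]23[C@@H](C1)OC[C@@H]2[C@@H](c1ccc(O)c(OC)c1)O[C@@H]3[C@H](CO[Si](C)(C)C(C)(C)C)Oc1ccc(CCCO[Si](C)(C)C(C)(C)C)cc1OC | intermediate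
34 | TIPS ether of 33 (aryl O-TIPS) | O=C1C=C[C@@]23[C@@H](C1)OC[C@@H]2[C@@H](c1ccc(O[Si](C(C)C)(C(C)C)C(C)C)c(OC)c1)O[C@@H]3[C@H](CO[Si](C)(C)C(C)(C)C)Oc1ccc(CCCO[Si](C)(C)C(C)(C)C)cc1OC | intermediate
35 | sodium dienolate of 34 (C7=C8 enolate; not isolated) | [Na+].[O-]C1C=C[C@@]23[C@@H](C=1)OC[C@@H]2[C@@H](c1ccc(O[Si](C(C)C)(C(C)C)C(C)C)c(OC)c1)O[C@@H]3[C@H](CO[Si](C)(C)C(C)(C)C)Oc1ccc(CCCO[Si](C)(C)C(C)(C)C)cc1OC | intermediate
36 | C7-hydroxy derivative of 34 (alpha'-hydroxy enone; C7 configuration open) | O=C1C=C[C@@]23[C@@H](C1O)OC[C@@H]2[C@@H](c1ccc(O[Si](C(C)C)(C(C)C)C(C)C)c(OC)c1)O[C@@H]3[C@H](CO[Si](C)(C)C(C)(C)C)Oc1ccc(CCCO[Si](C)(C)C(C)(C)C)cc1OC | intermediate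
37 | diosphenol: 7-hydroxy analogue of 38 with the ether ring reopened (not isolated) | OC1=C[C@]2(C=CC1=O)[C@H](CO)[C@@H](c1ccc(O[Si](C(C)C)(C(C)C)C(C)C)c(OC)c1)O[C@@H]2[C@H](CO[Si](C)(C)C(C)(C)C)Oc1ccc(CCCO[Si](C)(C)C(C)(C)C)cc1OC | intermediate
38 | tris-silyl ether of 39: (1S,3S,4R,5S)-4-(hydroxymethyl)-7-methoxy-3-[3-methoxy-4-(TIPS-oxy)phenyl]-1-[(1S)-1-ArO-2-(TBS-oxy)ethyl]-2-oxaspiro[4.5]deca-6,9-dien-8-one | COC1=C[C@]2(C=CC1=O)[C@H](CO)[C@@H](c1ccc(O[Si](C(C)C)(C(C)C)C(C)C)c(OC)c1)O[C@@H]2[C@H](CO[Si](C)(C)C(C)(C)C)Oc1ccc(CCCO[Si](C)(C)C(C)(C)C)cc1OC | intermediate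
39 | (1S,3S,4R,5S)-3-(4-hydroxy-3-methoxyphenyl)-1-{(1S)-2-hydroxy-1-[4-(3-hydroxypropyl)-2-methoxyphenoxy]ethyl}-4-(hydroxymethyl)-7-methoxy-2-oxaspiro[4.5]deca-6,9-dien-8-one | COC1=C[C@]2(C=CC1=O)[C@H](CO)[C@@H](c1ccc(O)c(OC)c1)O[C@@H]2[C@H](CO)Oc1ccc(CCCO)cc1OC | target

## Step count and risks

Total step count: 22. Longest linear sequence: 17 steps (steps 1, 2, 5 to 8 and 12 to 22 from nitrile 1; the branch from phenol 7 through steps 3 to 8 and 12 to 22 is equally long).

**Step 14 (key step).** Three things may go wrong: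
- The product 26 is still a guaiacol with an activated hydrogen at C3, so oxidation may continue past the desired stage and open or degrade ring A.
- Oxygen may attack the ring carbons of the phenoxonium ion (ipso or ortho capture) before the C3 proton is lost.
- Phenoxyl radicals may couple before the second electron is removed.

Fallback: set out from lactone 16. Its lithium enolate is added to aldehyde 18 to give the beta-hydroxy lactone F1 (new bond anti to the C1 side chain, carbinol configuration immaterial). Reduction with LiAlH4 and the same basic methanolic work-up as in step 13 gives the benzylic alcohol triol F2. A catalytic amount of camphorsulfonic acid in CH2Cl2 ionises the para-hydroxybenzylic alcohol and closes ring A under thermodynamic control. The route is rejoined at 26.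

**Step 12.** Substitution at an enolate carbon flanked by the quaternary centre may be slow, leaving time for the labile, electron-rich bromide 20 to decompose. Anti-selectivity over the C1 side chain may also be incomplete.

Fallback: set out from lactone 16. The enolate is added to the stable aldehyde 18 as above, and the lithium alkoxide of F1 is acetylated in the flask with acetic anhydride to the beta-acetoxy lactone F3. Hydrogenolysis of the benzylic acetate (H2, Pd/C, ethyl acetate) removes the oxygen. The route is rejoined at 22.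

**Step 17.** Single-electron oxidation of the electron-rich ring D or of its benzylic methylene may compete with enol oxidation, and the second dehydrogenation may stall at the enone stage.

Fallback: set out from ketone 28 and use two rounds of Saegusa-Ito oxidation. Soft enolisation (TMSOTf, Et3N) gives the syn-arm trimethylsilyl enol ether F4 and its anti-arm regioisomer F5. Pd(OAc)2 in acetonitrile converts these into enones 29 and 30. A second silylation gives the silyl dienol ether F6 from 29 and the silyl dienol ether F7 from 30, and Pd(OAc)2 again converges both. The route is rejoined at 31.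

**Step 20.** The enolate may expel the C6 ether oxygen before oxygen transfer, reopening to a dienone alkoxide. The sulfonimine by-product may also add to the enolate.

Fallback: set out from 34 and avoid the enolate altogether. Mn(OAc)3 in refluxing benzene oxidises the alpha' position of the enone under non-basic conditions to the alpha'-acetoxy enone F8. Cold K2CO3 in methanol removes the acetyl group. The route is rejoined at 36.

**Step 21.** The ambident diosphenolate may be methylated on carbon (C6) instead of oxygen, and the heterogeneous carbonate may open the ether ring only slowly, leaving the alpha-ketol exposed to base.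

Fallback: set out from 36 and reverse the order of events. The C7 hydroxyl is methylated first under non-basic conditions (MeOTf, 2,6-di-tert-butyl-4-methylpyridine, CH2Cl2) to the C7 methyl ether F9. DBU then triggers the E1cB ring opening. The route is rejoined at 38.

## Further compounds

F1 | step 14 | beta-hydroxy lactone: (1S,4S)-8,8-ethylenedioxy-4-{hydroxy[4-(TBS-oxy)-3-methoxyphenyl]methyl}-1-[(1S)-1-ArO-2-(TBS-oxy)ethyl]-2-oxaspiro[4.5]decan-3-one (carbinol configuration open) | O=C1[C@H](C(O)c2ccc(O[Si](C)(C)C(C)(C)C)c(OC)c2)C2(CCC3(CC2)OCCO3)[C@H](O1)[C@H](CO[Si](C)(C)C(C)(C)C)Oc1ccc(CCCO[Si](C)(C)C(C)(C)C)cc1OC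
F2 | step 14 | benzylic alcohol triol: C3-hydroxy derivative of 24 (carbinol configuration open) | OC[C@H](C(O)c1ccc(O)c(OC)c1)C1(CCC2(CC1)OCCO2)[C@H](O)[C@H](CO[Si](C)(C)C(C)(C)C)Oc1ccc(CCCO[Si](C)(C)C(C)(C)C)cc1OC
F3 | step 12 | beta-acetoxy lactone: O-acetyl derivative of F1 | O=C1[C@H](C(OC(C)=O)c2ccc(O[Si](C)(C)C(C)(C)C)c(OC)c2)C2(CCC3(CC2)OCCO3)[C@H](O1)[C@H](CO[Si](C)(C)C(C)(C)C)Oc1ccc(CCCO[Si](C)(C)C(C)(C)C)cc1OC
F4 | step 17 | trimethylsilyl enol ether of 28 with the C7=C8 double bond (syn arm) | C[Si](C)(C)OC1=CC[C@]2(CC1)[C@H](COC(C)=O)[C@@H](c1ccc(OC(C)=O)c(OC)c1)O[C@@H]2[C@H](CO[Si](C)(C)C(C)(C)C)Oc1ccc(CCCO[Si](C)(C)C(C)(C)C)cc1OC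
F5 | step 17 | trimethylsilyl enol ether of 28 with the C8=C9 double bond (anti arm) | C[Si](C)(C)OC1=CC[C@@]2(CC1)[C@H](COC(C)=O)[C@@H](c1ccc(OC(C)=O)c(OC)c1)O[C@@H]2[C@H](CO[Si](C)(C)C(C)(C)C)Oc1ccc(CCCO[Si](C)(C)C(C)(C)C)cc1OC
F6 | step 17 | trimethylsilyl dienol ether of 29 (C6=C7 and C8=C9 double bonds) | C[Si](C)(C)OC1=CC[C@@]2(C=C1)[C@H](COC(C)=O)[C@@H](c1ccc(OC(C)=O)c(OC)c1)O[C@@H]2[C@H](CO[Si](C)(C)C(C)(C)C)Oc1ccc(CCCO[Si](C)(C)C(C)(C)C)cc1OC
F7 | step 17 | trimethylsilyl dienol ether of 30 (C7=C8 and C9=C10 double bonds) | C[Si](C)(C)OC1=CC[C@]2(C=C1)[C@H](COC(C)=O)[C@@H](c1ccc(OC(C)=O)c(OC)c1)O[C@@H]2[C@H](CO[Si](C)(C)C(C)(C)C)Oc1ccc(CCCO[Si](C)(C)C(C)(C)C)cc1OC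
F8 | step 20 | alpha'-acetoxy enone: C7-acetoxy derivative of 34 (C7 configuration open) | O=C1C=C[C@@]23[C@@H](C1OC(C)=O)OC[C@@H]2[C@@H](c1ccc(O[Si](C(C)C)(C(C)C)C(C)C)c(OC)c1)O[C@@H]3[C@H](CO[Si](C)(C)C(C)(C)C)Oc1ccc(CCCO[Si](C)(C)C(C)(C)C)cc1OC
F9 | step 21 | C7 methyl ether of 36 (C7 configuration open) | O=C1C=C[C@@]23[C@@H](C1OC)OC[C@@H]2[C@@H](c1ccc(O[Si](C(C)C)(C(C)C)C(C)C)c(OC)c1)O[C@@H]3[C@H](CO[Si](C)(C)C(C)(C)C)Oc1ccc(CCCO[Si](C)(C)C(C)(C)C)cc1OC
A1 | alternative 1 | trans-disubstituted alpha-methylene lactone: (4R,5S)-4-[(TBS-oxy)methyl]-5-[3-methoxy-4-(TIPS-oxy)phenyl]-3-methylideneoxolan-2-one | C=C1[C@H](CO[Si](C)(C)C(C)(C)C)[C@@H](c2ccc(O[Si](C(C)C)(C(C)C)C(C)C)c(OC)c2)OC1=O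
A2 | alternative 1 | trans-1-methoxy-3-(trimethylsilyloxy)buta-1,3-diene | CO/C=C/C(=C)O[Si](C)(C)C
A3 | alternative 1 | spiro lactone cyclohexenone (2-oxaspiro[4.5]dec-9-ene-1,8-dione bearing the C3 aryl and C4 silyloxymethyl groups) | O=C1CC[C@]2(C=C1)[C@H](CO[Si](C)(C)C(C)(C)C)[C@@H](c1ccc(O[Si](C(C)C)(C(C)C)C(C)C)c(OC)c1)OC2=O
A4 | alternative 2 | spiro lactol acetate (C1 acetoxy, anomeric configuration open) | COC1=C[C@]2(C=CC1=O)[C@H](CO[Si](C)(C)C(C)(C)C)[C@@H](c1ccc(O[Si](C(C)C)(C(C)C)C(C)C)c(OC)c1)OC2OC(C)=O
A5 | alternative 2 | ethyl diazoacetate | CCOC(=O)C=[N+]=[N-]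
A6 | alternative 2 | 2-methoxy-4-[3-(TBS-oxy)propyl]phenol | COc1cc(CCCO[Si](C)(C)C(C)(C)C)ccc1O
A7 | alternative 2 | alpha-aryloxy ester on C1 | COC1=C[C@]2(C=CC1=O)[C@H](CO[Si](C)(C)C(C)(C)C)[C@@H](c1ccc(O[Si](C(C)C)(C(C)C)C(C)C)c(OC)c1)O[C@@H]2[C@H](C(=O)OCC)Oc1ccc(CCCO[Si](C)(C)C(C)(C)C)cc1OC
A8 | alternative 3 | trans-1-aryl-2-[(triethylsilyloxy)methyl]spiro[2.5]octa-4,7-dien-6-one | O=C1C=CC2(C=C1)[C@H](CO[Si](CC)(CC)CC)[C@H]2c1ccc(O[Si](C(C)C)(C(C)C)C(C)C)c(OC)c1
A9 | alternative 3 | 3-(TBS-oxy)-2-oxopropanal | O=CC(=O)CO[Si](C)(C)C(C)(C)C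
A10 | alternative 3 | 1-acyl spiro dienone tetrahydrofuran | O=C1C=CC2(C=C1)[C@H](CO[Si](CC)(CC)CC)[C@@H](c1ccc(O[Si](C(C)C)(C(C)C)C(C)C)c(OC)c1)O[C@@H]2C(=O)CO[Si](C)(C)C(C)(C)C
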